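Everything rests on disconnecting ring B (the acetoxybutyl butenolide) at its spiro C–O bond together with the adjacent C–Br bond of ring C, the cyclobutane (Ca, Cd: spiro carbons of rings A and B; Cb, Cc: the CHBr carbons next to Ca and Cd). The key step exploits the anti relationship of the ring B lactone oxygen on Cd and the bromine on Cc: bromolactonisation across a Cc=Cd cyclobutene closes ring B, forms both bonds and sets both stereocentres at once. The precursor is a spiro cyclobutene bearing ring A, the Cb bromine and, on Cd, a bromodienoate arm with its tert-butyl ester cis to the ring.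

Key step: step 11

Remark on faces: with ring C drawn flat, the upper face is the one that carries the ring A lactone oxygen on Ca; the lower face carries C4 of ring A (its C–Br carbon).
Remark on descriptors: the dienoate of 18 and 20 is 2E by the CIP rules (bromine outranks the ring carbon at C3), although ester carbonyl and cyclobutene are cis; this cis arrangement is what the key step needs.
Assumption: in step 5 the antipode of ProPhenol (2,6-bis{[2-(hydroxydiphenylmethyl)pyrrolidin-1-yl]methyl}-4-methylphenol) is chosen so that the 3R alcohol results; the sense is to be confirmed by MTPA ester analysis, and any minor 3S material should be removable after step 9 as a diastereomer.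

Step 1
Reactants: 1 1,2-bis(trimethylsilyloxy)cyclobut-1-ene
Product: 4 cyclobut-3-ene-1,2-dione, via cyclobutane-1,2-dione 2 (not isolated), via 3-bromocyclobutane-1,2-dione 3 (not isolated)
Conditions: Br2 (2.0 equiv), CH2Cl2/pentane, −60 → 20 °C; volatiles removed in vacuo; sublimation in the dark
Reagents that add atoms: none
Why: Bromine oxidatively desilylates the acyloin bis-silyl ether to dione 2, then α-brominates it to 3, and E1cB loss of HBr gives the ene-dione (bromination–dehydrobromination); no stereocentre is formed.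

Step 2
Reactants: 5 ethyl 2-oxohexanoate
Product: 6 ethyl 2-(dibromomethylidene)hexanoate
Conditions: CBr4 (2 equiv), PPh3 (2 equiv), Zn (2 equiv), CH2Cl2, 20 °C, 24 h; then 5, 0 → 20 °C
Reagents that add atoms: tetrabromomethane, BrC(Br)(Br)Br
Why: Ramirez dibromoolefination (Wittig reaction of Ph3P=CBr2) should work well on the strongly electrophilic keto group of an α-keto ester; no stereocentre is formed.

Step 3
Reactants: 6 ethyl 2-(dibromomethylidene)hexanoate; 4 cyclobut-3-ene-1,2-dione
Product: 9 racemic 8-bromo-7-butyl-5-oxaspiro[3.4]octa-2,7-diene-1,6-dione (ring A spiro-fused at Ca to a cyclobutenone), via magnesium carbenoid 7 (not isolated), via chloromagnesium alkoxide 8 (not isolated)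
Conditions: 6, iPrMgCl·LiCl (1.0 equiv), THF, −78 °C; cannulated into 4 (1.3 equiv), THF, −78 → −20 °C; aq NH4Cl
Reagents that add atoms: none
Why: The ester carbonyl directs bromine–magnesium exchange to the cis bromine, and 1,2-addition of this chelated alkenylmagnesium carbenoid to one carbonyl of the strained dione places the alkoxide cis to the ethyl ester, so it lactonises to ring A (carbenoid addition–lactonisation to a 4-bromobutenolide); Ca forms as a racemate.

Step 4
Reactants: 9 racemic 8-bromo-7-butyl-5-oxaspiro[3.4]octa-2,7-diene-1,6-dione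
Product: 10 (4R)-8-bromo-7-butyl-5-oxaspiro[3.4]octa-2,7-diene-1,6-dione
Conditions: preparative SFC, amylose tris(3,5-dimethylphenylcarbamate) phase, CO2/MeOH, 35 °C
Reagents that add atoms: none
Why: Resolution on a chiral stationary phase is routine for a small, rigid, UV-active ketone and supplies Ca in the required sense, to be assigned by anomalous-dispersion X-ray analysis (two bromine atoms) before use.

Step 5
Reactants: 11 butanal; 12 tert-butyl diazoacetate
Product: 13 tert-butyl (3R)-2-diazo-3-hydroxyhexanoate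
Conditions: nBu2Mg (10 mol %), ProPhenol (5 mol %), cis-cyclopentane-1,2-diol (5 mol %), THF, −20 °C
Reagents that add atoms: none
Why: Catalytic asymmetric direct aldol addition of a diazoacetate under dinuclear magnesium–ProPhenol catalysis, in which the chiral pocket selects the aldehyde face and sets C3 as R; the diazo group serves as a masked ketone.

Step 6
Reactants: 13 tert-butyl (3R)-2-diazo-3-hydroxyhexanoate
Product: 14 tert-butyl (3R)-3-{[tert-butyl(dimethyl)silyl]oxy}-2-diazohexanoate
Conditions: TBSCl, imidazole, DMF, 0 → 20 °C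
Reagents that add atoms: tert-butyldimethylsilyl chloride, CC(C)(C)[Si](C)(C)Cl
Why: Imidazole-mediated silylation of a secondary alcohol is tolerated by the acceptor-stabilised diazo ester and does not touch the stereocentre.

Step 7
Reactants: 14 tert-butyl (3R)-3-{[tert-butyl(dimethyl)silyl]oxy}-2-diazohexanoate
Product: 15 tert-butyl (3R)-3-{[tert-butyl(dimethyl)silyl]oxy}-2-oxohexanoate
Conditions: dimethyldioxirane (acetone solution, 1.2 equiv), CH2Cl2, 0 °C
Reagents that add atoms: dimethyldioxirane, CC1(C)OO1
Why: Oxygen-atom transfer to the diazo carbon with loss of N2 (diazo-to-carbonyl oxidation) unmasks the α-keto ester under neutral conditions that should not epimerise the adjacent silyloxy centre.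

Step 8
Reactants: 15 tert-butyl (3R)-3-{[tert-butyl(dimethyl)silyl]oxy}-2-oxohexanoate
Product: 16 tert-butyl 3,3-dibromo-2-[(1R)-1-{[tert-butyl(dimethyl)silyl]oxy}butyl]prop-2-enoate
Conditions: CBr4 (2 equiv), PPh3 (2 equiv), Zn (2 equiv), CH2Cl2, 20 °C, 24 h; then 15, 0 → 20 °C
Reagents that add atoms: tetrabromomethane, BrC(Br)(Br)Br
Why: Ramirez dibromoolefination with the zinc-generated ylide avoids Ph3PBr2, which would attack the silyl ether, and the near-neutral medium should leave the α-stereocentre intact.

Step 9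
Reactants: 16 tert-butyl 3,3-dibromo-2-[(1R)-1-{[tert-butyl(dimethyl)silyl]oxy}butyl]prop-2-enoate; 10 (4R)-8-bromo-7-butyl-5-oxaspiro[3.4]octa-2,7-diene-1,6-dione
Product: 18 tert-butyl (2E)-3-bromo-3-[(1R,4R)-8-bromo-7-butyl-1-hydroxy-6-oxo-5-oxaspiro[3.4]octa-2,7-dien-1-yl]-2-[(1R)-1-{[tert-butyl(dimethyl)silyl]oxy}butyl]prop-2-enoate, via magnesium carbenoid 17 (not isolated)
Conditions: 16 (1.2 equiv), iPrMgCl·LiCl (1.15 equiv), THF, −78 °C; then 10, −78 °C; AcOH, −78 °C
Reagents that add atoms: none
Why: Ester-directed bromine–magnesium exchange (the bulky silyl ether does not chelate) gives the alkenylmagnesium carbenoid, whose 1,2-addition to the strained ketone should occur on the upper face, past the small lactone oxygen and away from C4 of ring A and its bromine, so that the Cd hydroxyl lies on the lower face (1R); the tert-butyl ester and the cold quench prevent lactonisation and ring opening of the alkoxide.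

Step 10
Reactants: 18 the tertiary cyclobutenol of step 9
Product: 20 tert-butyl (2E)-3-bromo-3-[(3S,4S)-3,8-dibromo-7-butyl-6-oxo-5-oxaspiro[3.4]octa-1,7-dien-1-yl]-2-[(1R)-1-{[tert-butyl(dimethyl)silyl]oxy}butyl]prop-2-enoate, via allylic bromosulfite 19 (not isolated)
Conditions: SOBr2 (1.2 equiv), 2,6-di-tert-butyl-4-methylpyridine (1.5 equiv), Et2O, −40 → 0 °C
Reagents that add atoms: thionyl bromide, O=S(Br)Br
Why: SNi′ collapse of the allylic bromosulfite through a six-membered transition state delivers bromine to Cb on the lower face, the face the oxygen leaves at Cd (syn 1,3-transposition), which sets Cb as S and moves the alkene into conjugation as Cc=Cd; the hindered pyridine traps HBr without attacking sulfur, and the electron-poor skeleton disfavours free ionisation.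

Step 11
Reactants: 20 the tert-butyl dienoate of step 10
Product: 22 (5S,6S,11R,12R)-4,10,11,12-tetrabromo-3-butyl-9-[(1R)-1-{[tert-butyl(dimethyl)silyl]oxy}butyl]-1,7-dioxadispiro[4.0.4^6.2^5]dodeca-3,9-diene-2,8-dione, via tert-butoxyfuranium ion 21 (not isolated)
Conditions: NBS (1.3 equiv), Ph3P=S (10 mol %), CH2Cl2, 0 → 20 °C, dark
Reagents that add atoms: N-bromosuccinimide, O=C1CCC(=O)N1Br
Why: Lewis-base-activated NBS transfers Br+ to the cyclobutene Cc=Cd on the upper face, the carbonyl oxygen of the cis-held tert-butyl ester opens the bromonium ion at Cd from the lower face, and the resulting tert-butoxyfuranium ion 21 loses isobutene to give the lactone. The closest known reaction type is the halolactonisation of (2Z)-2,4-dienoic acids and their esters to 5-(1-haloalkyl)butenolides. Ring B closes in the 5-exo mode, the oxygen attacking the proximal bromonium carbon Cd so that Cc stays outside the new ring. Cc (R) is set by the face of bromonium formation, which the Cb bromine and C4 of ring A, both on the lower face, direct to the upper face, and Cd (S) follows from the obligatory backside opening, which puts the lactone oxygen anti to the new bromine and that bromine trans to the one on Cb. The step needs chemoselectivity for the cyclobutene over the two other alkenes, secured by their conjugation to a carbonyl and their vinylic bromine, and 5-exo rather than 6-endo closure, secured by the cis geometry of the arm and the tertiary character of Cd.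

Step 12
Reactants: 22 the silyl-protected target of step 11
Product: 23 (5S,6S,11R,12R)-4,10,11,12-tetrabromo-3-butyl-9-[(1R)-1-hydroxybutyl]-1,7-dioxadispiro[4.0.4^6.2^5]dodeca-3,9-diene-2,8-dione
Conditions: HF·pyridine, pyridine, THF, 0 → 20 °C
Reagents that add atoms: none
Why: Buffered fluoride cleavage of a secondary silyl ether (desilylation) should leave the lactones and all C–Br bonds intact and touches no stereocentre.

Step 13
Reactants: 23 the secondary alcohol of step 12
Product: 24 (5S,6S,11R,12R)-3-[(1R)-1-(acetyloxy)butyl]-4,10,11,12-tetrabromo-9-butyl-1,7-dioxadispiro[4.0.4^6.2^5]dodeca-3,9-diene-2,8-dione (CNP0268004.1)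
Conditions: Ac2O, pyridine, DMAP (cat.), CH2Cl2, 0 °C
Reagents that add atoms: acetic anhydride, CC(=O)OC(C)=O
Why: DMAP-catalysed O-acylation (nucleophilic catalysis) of the secondary alcohol proceeds with retention because the C–O bond is not broken, and pyridine is too weak a base to eliminate HBr from the trans-dibromocyclobutane.

Compound list
1 | 1,2-bis(trimethylsilyloxy)cyclobut-1-ene | C[Si](C)(C)OC1=C(O[Si](C)(C)C)CC1 | starting material
2 | cyclobutane-1,2-dione | O=C1CCC1=O | intermediate (not isolated)
3 | 3-bromocyclobutane-1,2-dione (racemic) | O=C1CC(Br)C1=O | intermediate (not isolated)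
4 | cyclobut-3-ene-1,2-dione | O=C1C=CC1=O | intermediate
5 | ethyl 2-oxohexanoate | CCCCC(=O)C(=O)OCC | starting material
6 | ethyl 2-(dibromomethylidene)hexanoate | CCCCC(=C(Br)Br)C(=O)OCC | intermediate
7 | ethyl (2E)-3-bromo-2-butyl-3-(chloromagnesio)prop-2-enoate (magnesium cis to the ester) | CCCC/C(=C(\Br)[Mg]Cl)C(=O)OCC | intermediate (not isolated)
8 | ethyl (2E)-3-bromo-2-butyl-3-[1-(chloromagnesiooxy)-4-oxocyclobut-2-en-1-yl]prop-2-enoate (racemic; ring cis to the ester) | CCCC/C(=C(\Br)C1(O[Mg]Cl)C=CC1=O)C(=O)OCC | intermediate (not isolated)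
9 | racemic 8-bromo-7-butyl-5-oxaspiro[3.4]octa-2,7-diene-1,6-dione | CCCCC1=C(Br)C2(OC1=O)C=CC2=O | intermediate
10 | (4R)-8-bromo-7-butyl-5-oxaspiro[3.4]octa-2,7-diene-1,6-dione | CCCCC1=C(Br)[C@@]2(OC1=O)C=CC2=O | intermediate
11 | butanal | CCCC=O | starting material
12 | tert-butyl diazoacetate | [N-]=[N+]=CC(=O)OC(C)(C)C | starting material
13 | tert-butyl (3R)-2-diazo-3-hydroxyhexanoate | CCC[C@@H](O)C(=[N+]=[N-])C(=O)OC(C)(C)C | intermediate
14 | tert-butyl (3R)-3-{[tert-butyl(dimethyl)silyl]oxy}-2-diazohexanoate | CCC[C@@H](O[Si](C)(C)C(C)(C)C)C(=[N+]=[N-])C(=O)OC(C)(C)C | intermediate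
15 | tert-butyl (3R)-3-{[tert-butyl(dimethyl)silyl]oxy}-2-oxohexanoate | CCC[C@@H](O[Si](C)(C)C(C)(C)C)C(=O)C(=O)OC(C)(C)C | intermediate
16 | tert-butyl 3,3-dibromo-2-[(1R)-1-{[tert-butyl(dimethyl)silyl]oxy}butyl]prop-2-enoate | CCC[C@@H](O[Si](C)(C)C(C)(C)C)C(=C(Br)Br)C(=O)OC(C)(C)C | intermediate
17 | tert-butyl (2E)-3-bromo-3-(chloromagnesio)-2-[(1R)-1-{[tert-butyl(dimethyl)silyl]oxy}butyl]prop-2-enoate (magnesium cis to the ester) | CCC[C@@H](O[Si](C)(C)C(C)(C)C)/C(=C(\Br)[Mg]Cl)C(=O)OC(C)(C)C | intermediate (not isolated)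
18 | tert-butyl (2E)-3-bromo-3-[(1R,4R)-8-bromo-7-butyl-1-hydroxy-6-oxo-5-oxaspiro[3.4]octa-2,7-dien-1-yl]-2-[(1R)-1-{[tert-butyl(dimethyl)silyl]oxy}butyl]prop-2-enoate | CCCCC1=C(Br)[C@@]2(OC1=O)C=C[C@]2(O)/C(Br)=C(\C(=O)OC(C)(C)C)[C@@H](CCC)O[Si](C)(C)C(C)(C)C | intermediate
19 | bromosulfite ester of 18 (OS(=O)Br on Cd) | CCCCC1=C(Br)[C@@]2(OC1=O)C=C[C@]2(OS(Br)=O)/C(Br)=C(\C(=O)OC(C)(C)C)[C@@H](CCC)O[Si](C)(C)C(C)(C)C | intermediate (not isolated)
20 | tert-butyl (2E)-3-bromo-3-[(3S,4S)-3,8-dibromo-7-butyl-6-oxo-5-oxaspiro[3.4]octa-1,7-dien-1-yl]-2-[(1R)-1-{[tert-butyl(dimethyl)silyl]oxy}butyl]prop-2-enoate (key-step precursor) | CCCCC1=C(Br)[C@@]2(OC1=O)[C@@H](Br)C=C2/C(Br)=C(\C(=O)OC(C)(C)C)[C@@H](CCC)O[Si](C)(C)C(C)(C)C | intermediate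
21 | ring-closed 2-tert-butoxyfuranium ion of ring B, succinimide anion as counter-ion | CCCCC1=C(Br)[C@@]2(OC1=O)[C@@H](Br)[C@H](Br)[C@@]21[O+]=C(OC(C)(C)C)C([C@@H](CCC)O[Si](C)(C)C(C)(C)C)=C1Br.O=C1CCC(=O)[N-]1 | intermediate (not isolated)
22 | (5S,6S,11R,12R)-4,10,11,12-tetrabromo-3-butyl-9-[(1R)-1-{[tert-butyl(dimethyl)silyl]oxy}butyl]-1,7-dioxadispiro[4.0.4^6.2^5]dodeca-3,9-diene-2,8-dione (key-step product) | CCCCC1=C(Br)[C@@]2(OC1=O)[C@@H](Br)[C@H](Br)[C@@]21OC(=O)C([C@@H](CCC)O[Si](C)(C)C(C)(C)C)=C1Br | intermediate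
23 | (5S,6S,11R,12R)-4,10,11,12-tetrabromo-3-butyl-9-[(1R)-1-hydroxybutyl]-1,7-dioxadispiro[4.0.4^6.2^5]dodeca-3,9-diene-2,8-dione | CCCCC1=C(Br)[C@@]2(OC1=O)[C@@H](Br)[C@H](Br)[C@@]21OC(=O)C([C@@H](CCC)O)=C1Br | intermediate
24 | (5S,6S,11R,12R)-3-[(1R)-1-(acetyloxy)butyl]-4,10,11,12-tetrabromo-9-butyl-1,7-dioxadispiro[4.0.4^6.2^5]dodeca-3,9-diene-2,8-dione | CCCCC1=C(Br)[C@@]2(OC1=O)[C@@H](Br)[C@H](Br)[C@@]21OC(=O)C([C@@H](CCC)OC(C)=O)=C1Br | target

Total step count: 13 (12 reactions and one resolution).
Longest linear sequence: 9 steps (steps 5 to 13, from butanal and tert-butyl diazoacetate).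

Steps most likely to fail

Step 11 (key step). Bromenium transfer to the cyclobutene, which is conjugated to the bromoacrylate and carries an allylic bromine, may be too slow. Ionisation of the allylic bromide or 6-endo closure could then compete. The fallback changes the nucleophile from ester to carboxylate and sets out from 20. The tert-butyl ester is cleaved with aqueous H3PO4 (85 %) in toluene at 20 °C, conditions that spare secondary silyl ethers. This should give (2E)-3-bromo-3-[(3S,4S)-3,8-dibromo-7-butyl-6-oxo-5-oxaspiro[3.4]octa-1,7-dien-1-yl]-2-[(1R)-1-{[tert-butyl(dimethyl)silyl]oxy}butyl]prop-2-enoic acid F1. Classical bromolactonisation of its sodium salt (NBS, NaHCO3, MeCN, 0 °C), in which the more nucleophilic carboxylate assists the bromenium transfer, returns to the route at 22.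

Step 10. The bromosulfite may ionise before it collapses. That would lose the facial memory at Cb, let the ester carbonyl capture Cd, or let HBr strip the silyl ether. The fallback separates transposition from halogenation and sets out from 18. Ph3SiOReO3 (2 mol %) in Et2O at −50 °C should induce a suprafacial 1,3-transposition through the perrhenate ester, driven by conjugation. It gives tert-butyl (2E)-3-bromo-3-[(3S,4S)-8-bromo-7-butyl-3-hydroxy-6-oxo-5-oxaspiro[3.4]octa-1,7-dien-1-yl]-2-[(1R)-1-{[tert-butyl(dimethyl)silyl]oxy}butyl]prop-2-enoate F2, with the hydroxyl on the lower face of Cb. SOBr2 in 1,4-dioxane at 10 °C converts F2 into the bromosulfite of F2 F3, which is not isolated. This collapses with retention (SNi with solvent participation); its only allylic alternative, a tertiary non-conjugated bromide, is disfavoured. The sequence returns to the route at 20.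

Step 9. Facial discrimination in the addition to 10 rests only on a lactone oxygen versus an sp2 carbon on Ca and may be poor; the alkoxide may also lactonise or open. The fallback reverses the order of the two carbenoid additions so that the much larger arm controls the second one. It sets out from 4, 16 and 6 and bypasses steps 3 and 4. Carbenoid 17 is added to dione 4 (THF, −78 °C, AcOH quench). This gives tert-butyl (2E)-3-bromo-3-[(1R)-1-hydroxy-4-oxocyclobut-2-en-1-yl]-2-[(1R)-1-{[tert-butyl(dimethyl)silyl]oxy}butyl]prop-2-enoate F4 together with its epimer at the new carbinol carbon. Both are single enantiomers and are separated by chromatography, which replaces the resolution. F4 is deprotonated with iPrMgCl (1.0 equiv, −78 °C) and treated with carbenoid 7. Addition to the remaining ketone should occur anti to the arm and syn to the magnesium alkoxide, so sterics and chelation point the same way. It gives the bis(chloromagnesium) alkoxide adduct F5, which is not isolated. On warming to −20 °C the new alkoxide lactonises onto the ethyl ester and the sequence returns to the route at 18.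

Further compounds
F1 | step 11 | (2E)-3-bromo-3-[(3S,4S)-3,8-dibromo-7-butyl-6-oxo-5-oxaspiro[3.4]octa-1,7-dien-1-yl]-2-[(1R)-1-{[tert-butyl(dimethyl)silyl]oxy}butyl]prop-2-enoic acid | CCCCC1=C(Br)[C@@]2(OC1=O)[C@@H](Br)C=C2/C(Br)=C(\C(O)=O)[C@@H](CCC)O[Si](C)(C)C(C)(C)C
F2 | step 10 | tert-butyl (2E)-3-bromo-3-[(3S,4S)-8-bromo-7-butyl-3-hydroxy-6-oxo-5-oxaspiro[3.4]octa-1,7-dien-1-yl]-2-[(1R)-1-{[tert-butyl(dimethyl)silyl]oxy}butyl]prop-2-enoate | CCCCC1=C(Br)[C@@]2(OC1=O)[C@@H](O)C=C2/C(Br)=C(\C(=O)OC(C)(C)C)[C@@H](CCC)O[Si](C)(C)C(C)(C)C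
F3 | step 10 | bromosulfite ester of F2 | CCCCC1=C(Br)[C@@]2(OC1=O)[C@@H](OS(Br)=O)C=C2/C(Br)=C(\C(=O)OC(C)(C)C)[C@@H](CCC)O[Si](C)(C)C(C)(C)C
F4 | step 9 | tert-butyl (2E)-3-bromo-3-[(1R)-1-hydroxy-4-oxocyclobut-2-en-1-yl]-2-[(1R)-1-{[tert-butyl(dimethyl)silyl]oxy}butyl]prop-2-enoate | O=C1C=C[C@]1(O)/C(Br)=C(\C(=O)OC(C)(C)C)[C@@H](CCC)O[Si](C)(C)C(C)(C)C
F5 | step 9 | bis(chloromagnesium) alkoxide of the adduct of F4 and 7 (cyclobut-3-ene-1,2-diolate carrying both arms, oxygens trans) | CCCC/C(=C(\Br)[C@@]1(O[Mg]Cl)C=C[C@]1(O[Mg]Cl)/C(Br)=C(\C(=O)OC(C)(C)C)[C@@H](CCC)O[Si](C)(C)C(C)(C)C)C(=O)OCC
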